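**Plan**

- Retrosynthesis: the acid and the C1 ketone go back to silyl-protected alcohols and the C4 acetate to a tertiary carbinol. The ring is then cut at C3–C4, the chain at C4–C1' (octyl chain) and at C5–C1 (aldol bond).
- Enabling feature: in the cyclopentenone ring, C3 is the β-carbon of the enone and C4 is the oxygen-bearing quaternary carbon. Both are acceptor carbons, so their bond is made with reversed polarity from a (Z)-alkenyl iodide (C3) and a chain ketone (C4) using CrCl2/NiCl2.
- Forward order: acylated auxiliary → syn-aldol with (Z)-3-iodoacrolein (C5–C1) → Weinreb amide and silyl ether → Grignard addition (C4–C1') → ring closure at C3–C4 (the only ring) → acetate, desilylation, oxidation.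
- Stereochemistry: C5 comes from the (R)-benzyloxazolidinone. C4 is set by C5 during ring closure (chain trans, oxygen cis to the pentenyl group). The C1 carbinol is a temporary stereocentre, oxidised away in the last step.
- Both Z-alkenes come with the building blocks: (Z)-hept-4-enoic acid, and anti hydroiodination of ethyl propiolate.

Key step: step 9

Remark: ring numbering of the target (C1 carbonyl, C2=C3 alkene, C4 acetoxy carbon, C5 pentenyl carbon) is used for the corresponding carbons of all intermediates; TBS = tert-butyldimethylsilyl.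
Remark: aluminium, boron, magnesium and chromium alkoxides that exist only until the work-up of a step are taken as bound forms of its product and are not numbered.

**Route**

Step 1
Reactants: 1 (4Z)-hept-4-enoic acid; 2 (4R)-4-benzyl-1,3-oxazolidin-2-one
Product: 4 (4R)-4-benzyl-3-[(4Z)-hept-4-enoyl]-1,3-oxazolidin-2-one, via (4Z)-hept-4-enoic pivalic anhydride 3 (not isolated)
Conditions: PivCl, Et3N, THF, −20 °C; then LiCl, 2, −20 °C → rt
Reagents that add atoms: none
Why: N-acylation of the oxazolidinone through the mixed pivalic anhydride (LiCl-assisted acyl transfer) is the standard mild entry to Evans imides and leaves the Z-alkene untouched; no stereocentre is formed.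

Step 2
Reactants: 5 ethyl propiolate
Product: 6 ethyl (2Z)-3-iodoprop-2-enoate
Conditions: NaI, AcOH, 70 °C
Reagents that add atoms: sodium iodide, [Na+].[I-]
Why: Conjugate hydroiodination of the ynoate, in which iodide adds and the allenolate is protonated anti to iodine, should give the Z-β-iodoacrylate under kinetic control.

Step 3
Reactants: 6 ethyl (2Z)-3-iodoprop-2-enoate
Product: 7 (2Z)-3-iodoprop-2-enal
Conditions: iBu2AlH, CH2Cl2, −78 °C; aq. KNaC4H4O6 (potassium sodium tartrate); dried cold CH2Cl2 solution used at once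
Reagents that add atoms: none
Why: Partial ester reduction with iBu2AlH at −78 °C stops at the aluminium hemiacetal, which releases the aldehyde only on work-up, and the Z geometry should persist if the solution is kept cold, neutral, dark and unconcentrated.

Step 4
Reactants: 4 (4R)-4-benzyl-3-[(4Z)-hept-4-enoyl]-1,3-oxazolidin-2-one; 7 (2Z)-3-iodoprop-2-enal
Product: 9 (4R)-4-benzyl-3-[(2R,4Z)-2-[(1R,2Z)-1-hydroxy-3-iodoprop-2-en-1-yl]hept-4-enoyl]-1,3-oxazolidin-2-one, via dibutylboron (Z)-enolate 8 (not isolated)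
Conditions: Bu2BOTf, iPr2NEt, CH2Cl2, −78 → 0 °C; then 7 in CH2Cl2, −78 → −20 °C; then pH 7 buffer (NaH2PO4/Na2HPO4), MeOH, 30% H2O2, 0 °C
Reagents that add atoms: none
Why: Evans syn-aldol reaction, in which the Z-boron enolate reacts through a Zimmerman–Traxler chair with the aldehyde approaching the enolate face remote from the benzyl group of the dipole-minimised auxiliary, so that C5 (R in the adduct) and the syn carbinol C1 (R) are set together.

Step 5
Reactants: 9 (4R)-4-benzyl-3-[(2R,4Z)-2-[(1R,2Z)-1-hydroxy-3-iodoprop-2-en-1-yl]hept-4-enoyl]-1,3-oxazolidin-2-one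
Product: 10 (2R,4Z)-2-[(1R,2Z)-1-hydroxy-3-iodoprop-2-en-1-yl]-N-methoxy-N-methylhept-4-enamide
Conditions: MeNH(OMe)·HCl, AlMe3, CH2Cl2, 0 °C → rt; then 9, −10 → 0 °C; aq. HCl (0.5 M) work-up
Reagents that add atoms: N,O-dimethylhydroxylamine hydrochloride, CNOC.Cl
Why: Weinreb transamidation with the aluminium amide is assisted by the free β-hydroxyl group (its aluminium alkoxide delivers the amide to the exocyclic imide carbonyl), so the auxiliary should be released without epimerisation of C5 or retro-aldol cleavage.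

Step 6
Reactants: 10 (2R,4Z)-2-[(1R,2Z)-1-hydroxy-3-iodoprop-2-en-1-yl]-N-methoxy-N-methylhept-4-enamide
Product: 11 (2R,4Z)-2-[(1R,2Z)-1-[(tert-butyldimethylsilyl)oxy]-3-iodoprop-2-en-1-yl]-N-methoxy-N-methylhept-4-enamide
Conditions: TBSOTf, 2,6-lutidine, CH2Cl2, −78 → 0 °C
Reagents that add atoms: tert-butyldimethylsilyl triflate, CC(C)(C)[Si](C)(C)OS(=O)(=O)C(F)(F)F
Why: Silyl ether formation at the secondary allylic alcohol with the silyl triflate and a hindered base blocks retro-aldol and elimination pathways and installs the placeholder for the C1 ketone without touching either stereocentre.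

Step 7
Reactants: 12 8-bromooctan-1-ol
Product: 13 [(8-bromooctyl)oxy](tert-butyl)dimethylsilane
Conditions: TBSCl, imidazole, CH2Cl2, rt
Reagents that add atoms: tert-butyldimethylsilyl chloride, CC(C)(C)[Si](C)(C)Cl
Why: Imidazole-promoted silyl ether formation masks the primary alcohol so that the bromide can be turned into a Grignard reagent.

Step 8
Reactants: 13 [(8-bromooctyl)oxy](tert-butyl)dimethylsilane; 11 (2R,4Z)-2-[(1R,2Z)-1-[(tert-butyldimethylsilyl)oxy]-3-iodoprop-2-en-1-yl]-N-methoxy-N-methylhept-4-enamide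
Product: 15 (3Z,6R)-15-[(tert-butyldimethylsilyl)oxy]-6-[(1R,2Z)-1-[(tert-butyldimethylsilyl)oxy]-3-iodoprop-2-en-1-yl]pentadec-3-en-7-one, via {8-[(tert-butyldimethylsilyl)oxy]octyl}magnesium bromide 14 (not isolated)
Conditions: 13, Mg, THF, 40 °C; then 11, THF, 0 °C → rt; aq. NH4Cl
Reagents that add atoms: none
Why: Grignard addition to a Weinreb amide stops at the magnesium chelate, which gives the ketone only on work-up, so over-addition and enolisation at C5 are avoided, and a primary alkylmagnesium bromide should exchange only slowly with the alkenyl iodide at 0 °C.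

Step 9
Reactants: 15 (3Z,6R)-15-[(tert-butyldimethylsilyl)oxy]-6-[(1R,2Z)-1-[(tert-butyldimethylsilyl)oxy]-3-iodoprop-2-en-1-yl]pentadec-3-en-7-one
Product: 17 (1S,4S,5R)-4-[(tert-butyldimethylsilyl)oxy]-1-{8-[(tert-butyldimethylsilyl)oxy]octyl}-5-[(2Z)-pent-2-en-1-yl]cyclopent-2-en-1-ol, via alkenylchromium dichloride 16 (not isolated)
Conditions: CrCl2 (6 equiv), NiCl2 (5 mol%), degassed DMF (0.02 M), rt → 40 °C; then H2O
Reagents that add atoms: none
Why: CrCl2 reduces NiCl2 to zerovalent nickel, which inserts into the C3–I bond with retention of the Z geometry, and transmetalation to trivalent chromium gives alkenylchromium 16, whose C3 adds to the C4 ketone to give a chromium alkoxide that is hydrolysed on work-up. The closest known reaction type is the intramolecular Nozaki–Hiyama–Kishi coupling of an alkenyl iodide with a carbonyl group, which is established for ketone acceptors when a five- or six-membered ring forms, although ketones react more slowly than aldehydes. The cyclopentene ring closes in the 5-exo-trig mode, the carbonyl oxygen staying outside the ring and the Z-alkene becoming the ring C2=C3 bond. The new C4 stereocentre is controlled by the adjacent C5 centre: in the envelope-like transition state the octyl chain on the carbonyl carbon should turn to the ring face opposite the C5 pentenyl group, leaving the chromium-bound oxygen cis to it as the target requires. The step needs chemoselectivity for the ketone in a substrate with an epimerisable α-carbon, a β-silyloxy group and a skipped Z-alkene, which the non-basic and only weakly Lewis-acidic chromium reagent provides, and it needs a Z iodide, which the anti hydroiodination of step 2 secures. Face selectivity rests on the short tether and on the trans arrangement of the C1 silyloxy and C5 pentenyl groups inherited from the syn-aldol step, which lets both sit pseudo-equatorial while the ring closes.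

Step 10
Reactants: 17 (1S,4S,5R)-4-[(tert-butyldimethylsilyl)oxy]-1-{8-[(tert-butyldimethylsilyl)oxy]octyl}-5-[(2Z)-pent-2-en-1-yl]cyclopent-2-en-1-ol
Product: 18 (1S,4S,5R)-4-[(tert-butyldimethylsilyl)oxy]-1-{8-[(tert-butyldimethylsilyl)oxy]octyl}-5-[(2Z)-pent-2-en-1-yl]cyclopent-2-en-1-yl acetate
Conditions: Ac2O, DMAP, Et3N, CH2Cl2, rt → 40 °C
Reagents that add atoms: acetic anhydride, CC(=O)OC(C)=O
Why: DMAP-catalysed acyl transfer (Steglich-type acetylation) to the only free hydroxyl group works under basic, non-ionising conditions, so the tertiary allylic C–O bond is not broken and the C4 configuration is retained.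

Step 11
Reactants: 18 (1S,4S,5R)-4-[(tert-butyldimethylsilyl)oxy]-1-{8-[(tert-butyldimethylsilyl)oxy]octyl}-5-[(2Z)-pent-2-en-1-yl]cyclopent-2-en-1-yl acetate
Product: 19 (1S,4S,5R)-4-hydroxy-1-(8-hydroxyoctyl)-5-[(2Z)-pent-2-en-1-yl]cyclopent-2-en-1-yl acetate
Conditions: HF·pyridine, pyridine, THF, 0 °C → rt
Reagents that add atoms: none
Why: Fluoride-mediated cleavage of both silyl ethers in a pyridine-buffered medium should spare the tertiary allylic acetate, and the freed C1 hydroxyl lies trans to the acetate across the ring, so acyl migration is not expected.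

Step 12
Reactants: 19 (1S,4S,5R)-4-hydroxy-1-(8-hydroxyoctyl)-5-[(2Z)-pent-2-en-1-yl]cyclopent-2-en-1-yl acetate
Product: 21 8-[(1S,5S)-1-(acetyloxy)-4-oxo-5-[(2Z)-pent-2-en-1-yl]cyclopent-2-en-1-yl]octanoic acid, via enone aldehyde 20 (not isolated)
Conditions: CrO3, H2SO4, H2O, acetone, 0 °C; then iPrOH
Reagents that add atoms: water, O
Why: Jones oxidation converts the secondary allylic alcohol into the enone and the primary alcohol, through the aldehyde and its hydrate, into the acid in one operation, and the acetate, the Z-alkene and the C5 centre should survive the short, base-free reaction at 0 °C.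

**Compound list**

1 | (4Z)-hept-4-enoic acid | CC/C=C\CCC(=O)O | starting material
2 | (4R)-4-benzyl-1,3-oxazolidin-2-one | O=C1N[C@H](Cc2ccccc2)CO1 | starting material
3 | (4Z)-hept-4-enoic pivalic anhydride | CC/C=C\CCC(=O)OC(=O)C(C)(C)C | intermediate (not isolated)
4 | (4R)-4-benzyl-3-[(4Z)-hept-4-enoyl]-1,3-oxazolidin-2-one | CC/C=C\CCC(=O)N1[C@H](Cc2ccccc2)COC1=O | intermediate
5 | ethyl propiolate | CCOC(=O)C#C | starting material
6 | ethyl (2Z)-3-iodoprop-2-enoate | CCOC(=O)/C=C\I | intermediate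
7 | (2Z)-3-iodoprop-2-enal | O=C/C=C\I | intermediate (used as a cold solution)
8 | (4R)-4-benzyl-3-[(1Z,4Z)-1-[(dibutylboranyl)oxy]hepta-1,4-dien-1-yl]-1,3-oxazolidin-2-one (dibutylboron Z-enolate of 4) | CC/C=C\C/C=C(\OB(CCCC)CCCC)N1[C@H](Cc2ccccc2)COC1=O | intermediate (not isolated)
9 | (4R)-4-benzyl-3-[(2R,4Z)-2-[(1R,2Z)-1-hydroxy-3-iodoprop-2-en-1-yl]hept-4-enoyl]-1,3-oxazolidin-2-one | CC/C=C\C[C@@H](C(=O)N1[C@H](Cc2ccccc2)COC1=O)[C@@H](O)/C=C\I | intermediate
10 | (2R,4Z)-2-[(1R,2Z)-1-hydroxy-3-iodoprop-2-en-1-yl]-N-methoxy-N-methylhept-4-enamide | CC/C=C\C[C@@H](C(=O)N(C)OC)[C@@H](O)/C=C\I | intermediate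
11 | (2R,4Z)-2-[(1R,2Z)-1-[(tert-butyldimethylsilyl)oxy]-3-iodoprop-2-en-1-yl]-N-methoxy-N-methylhept-4-enamide | CC/C=C\C[C@@H](C(=O)N(C)OC)[C@@H](O[Si](C)(C)C(C)(C)C)/C=C\I | intermediate
12 | 8-bromooctan-1-ol | OCCCCCCCCBr | starting material
13 | [(8-bromooctyl)oxy](tert-butyl)dimethylsilane | CC(C)(C)[Si](C)(C)OCCCCCCCCBr | intermediate
14 | {8-[(tert-butyldimethylsilyl)oxy]octyl}magnesium bromide | CC(C)(C)[Si](C)(C)OCCCCCCCC[Mg]Br | intermediate (not isolated)
15 | (3Z,6R)-15-[(tert-butyldimethylsilyl)oxy]-6-[(1R,2Z)-1-[(tert-butyldimethylsilyl)oxy]-3-iodoprop-2-en-1-yl]pentadec-3-en-7-one | CC/C=C\C[C@@H](C(=O)CCCCCCCCO[Si](C)(C)C(C)(C)C)[C@@H](O[Si](C)(C)C(C)(C)C)/C=C\I | intermediate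
16 | alkenylchromium dichloride of 15 (CrCl2 in place of iodine, Z geometry kept) | CC/C=C\C[C@@H](C(=O)CCCCCCCCO[Si](C)(C)C(C)(C)C)[C@@H](O[Si](C)(C)C(C)(C)C)/C=C\[Cr](Cl)Cl | intermediate (not isolated)
17 | (1S,4S,5R)-4-[(tert-butyldimethylsilyl)oxy]-1-{8-[(tert-butyldimethylsilyl)oxy]octyl}-5-[(2Z)-pent-2-en-1-yl]cyclopent-2-en-1-ol (hydroxyl cis to pentenyl, silyloxy trans to pentenyl) | CC/C=C\C[C@@H]1[C@@H](O[Si](C)(C)C(C)(C)C)C=C[C@]1(CCCCCCCCO[Si](C)(C)C(C)(C)C)O | intermediate
18 | (1S,4S,5R)-4-[(tert-butyldimethylsilyl)oxy]-1-{8-[(tert-butyldimethylsilyl)oxy]octyl}-5-[(2Z)-pent-2-en-1-yl]cyclopent-2-en-1-yl acetate | CC/C=C\C[C@@H]1[C@@H](O[Si](C)(C)C(C)(C)C)C=C[C@]1(CCCCCCCCO[Si](C)(C)C(C)(C)C)OC(C)=O | intermediate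
19 | (1S,4S,5R)-4-hydroxy-1-(8-hydroxyoctyl)-5-[(2Z)-pent-2-en-1-yl]cyclopent-2-en-1-yl acetate | CC/C=C\C[C@@H]1[C@@H](O)C=C[C@]1(CCCCCCCCO)OC(C)=O | intermediate
20 | (1S,5S)-4-oxo-1-(8-oxooctyl)-5-[(2Z)-pent-2-en-1-yl]cyclopent-2-en-1-yl acetate | CC/C=C\C[C@@H]1C(=O)C=C[C@]1(CCCCCCCC=O)OC(C)=O | intermediate (not isolated)
21 | 8-[(1S,5S)-1-(acetyloxy)-4-oxo-5-[(2Z)-pent-2-en-1-yl]cyclopent-2-en-1-yl]octanoic acid | CC/C=C\C[C@@H]1C(=O)C=C[C@]1(CCCCCCCC(=O)O)OC(C)=O | target

**Step count**

Total steps: 12. Longest linear sequence: 10 steps (steps 2, 3, 4, 5, 6, 8, 9, 10, 11, 12, from ethyl propiolate 5 to 21).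

**Steps most likely to fail**

1. Step 9. The alkenylchromium may add too slowly to the hindered, enolisable ketone, so that protonation of the carbon–chromium bond (loss of iodine without ring closure) competes; or the two ketone faces may be told apart too poorly at C4. The fallback sets out from Weinreb amide 11 and closes the same C3–C4 bond onto an aldehyde, setting C4 afterwards by an intermolecular addition. Reduction of 11 with iBu2AlH (THF, −78 °C) should give (2R,4Z)-2-[(1R,2Z)-1-[(tert-butyldimethylsilyl)oxy]-3-iodoprop-2-en-1-yl]hept-4-enal F1. CrCl2 with catalytic NiCl2 in DMF then forms the alkenylchromium dichloride of the aldehyde F2, which is not isolated and cyclises onto the far more reactive aldehyde to give (4S,5S)-4-[(tert-butyldimethylsilyl)oxy]-5-[(2Z)-pent-2-en-1-yl]cyclopent-2-en-1-ol F3 as a mixture of carbinol epimers. Dess–Martin periodinane converts both epimers into (4S,5R)-4-[(tert-butyldimethylsilyl)oxy]-5-[(2Z)-pent-2-en-1-yl]cyclopent-2-en-1-one F4. Grignard reagent 14 is transmetalated with anhydrous CeCl3 (THF, −78 °C) to dichloro{8-[(tert-butyldimethylsilyl)oxy]octyl}cerium F5, which should add 1,2 to the ring carbonyl of F4 from the face opposite the neighbouring pentenyl group. This comes back to the route at cyclopentenol 17.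

2. Step 4. (Z)-3-Iodoacrolein may isomerise to the E form or polymerise before or during the aldol addition, which would erode the alkene geometry on which the ring closure depends. The fallback sets out from imide 4 and builds the Z-iodoalkene after the aldol reaction. Boron enolate 8 is combined with commercial [(4-methoxybenzyl)oxy]acetaldehyde in an Evans syn-aldol reaction to give (4R)-4-benzyl-3-[(2R,4Z)-2-{(1R)-1-hydroxy-2-[(4-methoxybenzyl)oxy]ethyl}hept-4-enoyl]-1,3-oxazolidin-2-one F6. Weinreb transamidation (AlMe3, MeNH(OMe)·HCl) should give (2R,4Z)-2-{(1R)-1-hydroxy-2-[(4-methoxybenzyl)oxy]ethyl}-N-methoxy-N-methylhept-4-enamide F7, and TBSOTf/2,6-lutidine its silyl ether (2R,4Z)-2-{(1R)-1-[(tert-butyldimethylsilyl)oxy]-2-[(4-methoxybenzyl)oxy]ethyl}-N-methoxy-N-methylhept-4-enamide F8. DDQ in CH2Cl2/pH 7 buffer removes the 4-methoxybenzyl group to give (2R,4Z)-2-{(1R)-1-[(tert-butyldimethylsilyl)oxy]-2-hydroxyethyl}-N-methoxy-N-methylhept-4-enamide F9. Dess–Martin periodinane gives (2R,4Z)-2-{(1R)-1-[(tert-butyldimethylsilyl)oxy]-2-oxoethyl}-N-methoxy-N-methylhept-4-enamide F10. Stork–Zhao olefination (Ph3P+CH2I I−, NaN(SiMe3)2, THF/DMPU, −78 °C) installs the (Z)-iodoalkene and comes back to the route at silyl ether 11.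

3. Step 12. The tertiary allylic acetate may ionise or hydrolyse in aqueous H2SO4 before the enone has formed, leading to allylic transposition or loss of the acetate. The fallback sets out from diol 19 and oxidises in two neutral or buffered stages. Dess–Martin periodinane with NaHCO3 in CH2Cl2 oxidises both alcohols to enone aldehyde 20, which is now isolated. A Pinnick oxidation (NaClO2, NaH2PO4, 2-methyl-2-butene, t-BuOH/H2O) then converts the aldehyde into the acid and comes back to the route at target 21. New compounds on this path: none F0.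

Further compounds
F1 | step 9 | (2R,4Z)-2-[(1R,2Z)-1-[(tert-butyldimethylsilyl)oxy]-3-iodoprop-2-en-1-yl]hept-4-enal | CC/C=C\C[C@@H](C=O)[C@@H](O[Si](C)(C)C(C)(C)C)/C=C\I
F2 | step 9 | alkenylchromium dichloride of the aldehyde (CrCl2 in place of iodine in F1) | CC/C=C\C[C@@H](C=O)[C@@H](O[Si](C)(C)C(C)(C)C)/C=C\[Cr](Cl)Cl
F3 | step 9 | (4S,5S)-4-[(tert-butyldimethylsilyl)oxy]-5-[(2Z)-pent-2-en-1-yl]cyclopent-2-en-1-ol (both C1 epimers) | CC/C=C\C[C@@H]1[C@@H](O[Si](C)(C)C(C)(C)C)C=CC1O
F4 | step 9 | (4S,5R)-4-[(tert-butyldimethylsilyl)oxy]-5-[(2Z)-pent-2-en-1-yl]cyclopent-2-en-1-one | CC/C=C\C[C@@H]1[C@@H](O[Si](C)(C)C(C)(C)C)C=CC1=O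
F5 | step 9 | dichloro{8-[(tert-butyldimethylsilyl)oxy]octyl}cerium | CC(C)(C)[Si](C)(C)OCCCCCCCC[Ce](Cl)Cl
F6 | step 4 | (4R)-4-benzyl-3-[(2R,4Z)-2-{(1R)-1-hydroxy-2-[(4-methoxybenzyl)oxy]ethyl}hept-4-enoyl]-1,3-oxazolidin-2-one | CC/C=C\C[C@@H](C(=O)N1[C@H](Cc2ccccc2)COC1=O)[C@@H](O)COCc1ccc(OC)cc1
F7 | step 4 | (2R,4Z)-2-{(1R)-1-hydroxy-2-[(4-methoxybenzyl)oxy]ethyl}-N-methoxy-N-methylhept-4-enamide | CC/C=C\C[C@@H](C(=O)N(C)OC)[C@@H](O)COCc1ccc(OC)cc1
F8 | step 4 | (2R,4Z)-2-{(1R)-1-[(tert-butyldimethylsilyl)oxy]-2-[(4-methoxybenzyl)oxy]ethyl}-N-methoxy-N-methylhept-4-enamide | CC/C=C\C[C@@H](C(=O)N(C)OC)[C@@H](O[Si](C)(C)C(C)(C)C)COCc1ccc(OC)cc1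
F9 | step 4 | (2R,4Z)-2-{(1R)-1-[(tert-butyldimethylsilyl)oxy]-2-hydroxyethyl}-N-methoxy-N-methylhept-4-enamide | CC/C=C\C[C@@H](C(=O)N(C)OC)[C@@H](O[Si](C)(C)C(C)(C)C)CO
F10 | step 4 | (2R,4Z)-2-{(1R)-1-[(tert-butyldimethylsilyl)oxy]-2-oxoethyl}-N-methoxy-N-methylhept-4-enamide | CC/C=C\C[C@@H](C(=O)N(C)OC)[C@@H](O[Si](C)(C)C(C)(C)C)C=O
F0 | step 12 | none | none
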